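**Assumptions (one line each)**
- The lipase (Candida antarctica lipase B) acylates the (R)-carbinol of 12, leaving the (S)-alcohol. If the opposite happens, the (S)-acetate is saponified to the same (S)-alcohol 13.
- The Sharpless epoxidation of methallyl alcohol is taken as ≥90% ee. Any minor enantiomer is removed as a diastereomer by HPLC after Step 23.

## Retrosynthetic overview
1. Lychnopholide ⇒ angelate ester of the C6 alcohol ⇐ macrocyclic α-methylene lactone 26.
2. C6–C7 bond, C6/C7 stereocentres, α-methylene lactone and the 10-membered ring all come from one intramolecular Nozaki–Hiyama–Kishi allylation (3-bromomethylbutenolide + C6 aldehyde).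
3. Ring order: 3(2H)-furanone first (desilylative 5-endo-dig oxa-Michael of a hydroxy-ynone), then the butenolide (RCM), then the 10-membered ring (NHK) last.
4. Ynone from a Sonogashira coupling of alkyne 9 (C4 quaternary centre from Sharpless AE of methallyl alcohol) with Z-vinyl iodide 14. The Z-iodide carries C8, set by lipase kinetic resolution.

## Route

**Step 1**
Reactants: 1, 2-methylprop-2-en-1-ol
Product: 2, (R)-(2-methyloxiran-2-yl)methyl pivalate (via (S)-2-methylglycidol, trapped in situ)
Conditions: Ti(OiPr)4 (5 mol%), L-(+)-DET (6 mol%), TBHP, 4 Å MS, CH2Cl2, –20 °C; then Me2S; then PivCl, Et3N, DMAP, –20→0 °C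
Reagents that add atoms: TBHP CC(C)(C)OO (supplies epoxide O); pivaloyl chloride CC(C)(C)C(=O)Cl
Why: Sharpless asymmetric epoxidation sets the C4 quaternary stereocentre by catalyst control. Pivaloylation in situ avoids isolating the volatile epoxy alcohol and avoids base-mediated Payne racemisation.

**Step 2**
Reactants: 2
Product: 3, (R)-2-hydroxy-2-methylpent-4-en-1-yl pivalate
Conditions: CH2=CHMgBr, CuI (10 mol%), THF, –30→0 °C
Reagents that add atoms: vinylmagnesium bromide C=C[Mg]Br
Why: The vinyl cuprate opens the epoxide at the unhindered CH2 (C5), so the C4 configuration is retained and C5–C6 is formed (Cu-catalysed Grignard epoxide opening).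

**Step 3**
Reactants: 3
Product: 4, (R)-2-(TBSO)-2-methylpent-4-en-1-yl pivalate
Conditions: TBSOTf, 2,6-lutidine, CH2Cl2, 0 °C
Reagents that add atoms: TBSOTf CC(C)(C)[Si](C)(C)OS(=O)(=O)C(F)(F)F
Why: Silyl triflate silylation of the tertiary alcohol; no stereocentre is touched.

**Step 4**
Reactants: 4
Product: 5, (R)-2-(TBSO)-2-methyl-4-oxobutyl pivalate
Conditions: OsO4 (2 mol%), NaIO4, 2,6-lutidine, dioxane/H2O, 25 °C
Reagents that add atoms: NaIO4 [Na+].[O-]I(=O)(=O)=O and OsO4 O=[Os](=O)(=O)=O (source of the carbonyl O)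
Why: Lemieux–Johnson cleavage converts the terminal alkene selectively into the C6 aldehyde; no stereocentre is affected because C4 is quaternary.

**Step 5**
Reactants: 5
Product: 6, (R)-2-(TBSO)-4,4-dimethoxy-2-methylbutyl pivalate
Conditions: HC(OMe)3, PPTS (20 mol%), MeOH, 40 °C
Reagents that add atoms: trimethyl orthoformate COC(OC)OC; methanol CO
Why: Acetalisation masks the C6 aldehyde so it survives the Grignard, Pd and Ru steps.

**Step 6**
Reactants: 6
Product: 7, (R)-2-(TBSO)-4,4-dimethoxy-2-methylbutan-1-ol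
Conditions: DIBAL-H (2.5 equiv), CH2Cl2, –78→0 °C
Reagents that add atoms: none
Why: Hydride reduction of the hindered pivalate frees the C3 primary alcohol; the acetal and the tertiary silyl ether survive.

**Step 7**
Reactants: 7
Product: 8, (R)-2-(TBSO)-4,4-dimethoxy-2-methylbutanal
Conditions: Dess–Martin periodinane, NaHCO3, CH2Cl2, 0→25 °C
Reagents that add atoms: none
Why: DMP oxidation gives a non-enolisable α-quaternary aldehyde, so C4 cannot epimerise.

**Step 8**
Reactants: 8
Product: 9, (R)-4-(TBSO)-6,6-dimethoxy-4-methylhex-1-yn-3-ol (C3 epimeric mixture)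
Conditions: HC≡CMgBr, THF, –78→0 °C
Reagents that add atoms: ethynylmagnesium bromide C#C[Mg]Br
Why: Grignard 1,2-addition installs the C1–C2 alkyne; the new C3 carbinol stereocentre is irrelevant because it is oxidised to the ynone later.

**Step 9**
Reactants: 10, acrolein
Product: 11, (±)-hex-1-en-4-yn-3-ol
Conditions: CH3C≡CMgBr, THF, –78 °C
Reagents that add atoms: 1-propynylmagnesium bromide CC#C[Mg]Br
Why: Alkynyl Grignard 1,2-addition to the enal gives the racemic enynol.

**Step 10**
Reactants: 11
Product: 12, (±)-(4Z)-5-iodohexa-1,4-dien-3-ol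
Conditions: Red-Al, Et2O, 0→25 °C; then EtOAc, –78 °C; then I2, THF, –78→25 °C
Reagents that add atoms: I2 II (Red-Al supplies hydride only)
Why: Alkoxide-directed trans-hydroalumination followed by iodinolysis places I on C10 cis to C8, giving the Z-vinyl iodide required for the C8/C1 cis geometry.

**Step 11**
Reactants: 12
Product: 13, (3S,4Z)-5-iodohexa-1,4-dien-3-ol (the (R)-acetate is a separable by-product)
Conditions: Novozym 435 (immobilised CAL-B lipase, a hydrolase), vinyl acetate (0.55 equiv), MTBE, 25 °C, stop at ~50% conversion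
Reagents that add atoms: none (vinyl acetate only acetylates the unwanted (R)-enantiomer)
Why: Lipase-catalysed kinetic resolution discriminates the bulky Z-iodoalkenyl group from the small vinyl group and sets the C8 configuration.

**Step 12**
Reactants: 13
Product: 14, tert-butyl{[(3S,4Z)-5-iodohexa-1,4-dien-3-yl]oxy}dimethylsilane
Conditions: TBSCl, imidazole, DMF, 0→25 °C
Reagents that add atoms: TBSCl CC(C)(C)[Si](C)(C)Cl
Why: Silylation protects C8–OH so that the next oxidation is selective; C8 is not touched.

**Step 13**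
Reactants: 15, ethyl 2-(hydroxymethyl)acrylate
Product: 16, ethyl 2-[(TBSO)methyl]acrylate
Conditions: TBSCl, imidazole, CH2Cl2, 0→25 °C
Reagents that add atoms: TBSCl CC(C)(C)[Si](C)(C)Cl
Why: Silyl protection of the allylic alcohol, which becomes C13 later.

**Step 14**
Reactants: 16
Product: 17, 2-[(TBSO)methyl]acrylic acid
Conditions: LiOH·H2O, THF/H2O, 0→25 °C; then pH 4 work-up
Reagents that add atoms: LiOH [Li+].[OH-]; water O
Why: Saponification of the ethyl ester; the primary TBS ether is stable to these conditions.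

**Step 15**
Reactants: 9, 14
Product: 18, Z-enyne: C=C[C@H](OTBS)/C=C(/C)C#CC(O)[C@@](C)(CC(OC)OC)OTBS (C3 epimeric mixture)
Conditions: Pd(PPh3)4 (5 mol%), CuI (10 mol%), i-Pr2NH, THF, 25 °C
Reagents that add atoms: none
Why: Sonogashira coupling proceeds with retention of the Z-vinyl iodide geometry and of C4 and C8.

**Step 16**
Reactants: 18
Product: 19, ynone (C3=O) with both TBS ethers
Conditions: DMP, NaHCO3, CH2Cl2, 0→25 °C
Reagents that add atoms: none
Why: Oxidation of the propargylic alcohol to the 4-silyloxy ynone removes the C3 stereocentre, which was not needed.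

**Step 17**
Reactants: 19
Product: 20, (2R)-2-(2,2-dimethoxyethyl)-5-[(1Z,3S)-3-hydroxy-1-methylpenta-1,4-dien-1-yl]-2-methylfuran-3(2H)-one
Conditions: TBAF, THF, 0 °C
Reagents that add atoms: none
Why: Fluoride removes both TBS groups; the tertiary alkoxide adds 5-endo-dig (oxa-Michael) to the ynone to form the 3(2H)-furanone, with C4–O retained and the Z-alkene preserved.

**Step 18**
Reactants: 20, 17
Product: 21, C8 ester of 20 with 17
Conditions: 17, 2,4,6-Cl3C6H2COCl, Et3N, THF, 25 °C; then 20, DMAP, toluene, 0→25 °C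
Reagents that add atoms: none (17 is a numbered reactant)
Why: Yamaguchi esterification by acyl transfer leaves the C8–O bond, and so the C8 configuration, unchanged.

**Step 19**
Reactants: 21
Product: 22, butenolide (C=C1CO-TBS, C8–H as drawn)
Conditions: Grubbs II (8 mol%), CH2Cl2 (5 mM), 40 °C
Reagents that add atoms: none (ethylene is lost)
Why: Ring-closing metathesis of the vinyl group with the α-substituted acrylate gives the 3-substituted 2(5H)-furanone, which carries C7 and C11 and leaves C8 untouched.

**Step 20**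
Reactants: 22
Product: 23, 3-(hydroxymethyl)butenolide
Conditions: HF·pyridine, pyridine, THF, 0 °C
Reagents that add atoms: none
Why: Buffered acidic desilylation avoids basic conditions that could epimerise the γ-acidic C8–H; the dimethyl acetal survives.

**Step 21**
Reactants: 23
Product: 24, 3-(bromomethyl)butenolide
Conditions: PPh3 (1.1 equiv), CBr4 (1.1 equiv), CH2Cl2, 0 °C
Reagents that add atoms: carbon tetrabromide BrC(Br)(Br)Br
Why: Appel bromination is neutral and converts the allylic alcohol to the allyl bromide by SN2; no stereocentre is involved.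

**Step 22**
Reactants: 24
Product: 25, C6 aldehyde
Conditions: TESOTf, 2,4,6-collidine, CH2Cl2, 0 °C; then H2O
Reagents that add atoms: water O
Why: Fujioka non-acidic acetal hydrolysis via the collidinium intermediate leaves the allyl bromide, furanone and butenolide intact.

**Step 23**
Reactants: 25
Product: 26, macrocyclic α-methylene lactone with free C6–OH
Conditions: CrCl2 (10 equiv), THF/DMF 4:1, 0.002 M, 25 °C, syringe-pump addition
Reagents that add atoms: none (H comes from work-up)
Why: In this intramolecular Nozaki–Hiyama–Kishi allylation, the allylchromium reacts through C7 via a chair Zimmerman–Traxler transition state. The ring-fixed E-allyl unit gives the anti C6/C7 relationship, attack anti to the C8 side chain gives the trans-fused lactone, and the exocyclic methylene forms at the same time.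

**Step 24**
Reactants: 26, 27 (angelic acid)
Product: 28, lychnopholide
Conditions: 27, 2,4,6-Cl3C6H2COCl, Et3N, THF, 25 °C; then 26, DMAP, toluene, 25 °C
Reagents that add atoms: none (27 is a numbered reactant)
Why: Yamaguchi esterification at mild temperature installs the Z-angelate without isomerisation to tiglate and without affecting any stereocentre.

## Compound list
1 | 2-methylprop-2-en-1-ol | CC(=C)CO | starting material
2 | (R)-(2-methyloxiran-2-yl)methyl pivalate | CC(C)(C)C(=O)OC[C@@]1(C)CO1 | intermediate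
3 | (R)-2-hydroxy-2-methylpent-4-en-1-yl pivalate | CC(C)(C)C(=O)OC[C@@](C)(CC=C)O | intermediate
4 | (R)-2-(TBSO)-2-methylpent-4-en-1-yl pivalate | CC(C)(C)C(=O)OC[C@@](C)(CC=C)O[Si](C)(C)C(C)(C)C | intermediate
5 | (R)-2-(TBSO)-2-methyl-4-oxobutyl pivalate | CC(C)(C)C(=O)OC[C@@](C)(CC=O)O[Si](C)(C)C(C)(C)C | intermediate
6 | (R)-2-(TBSO)-4,4-dimethoxy-2-methylbutyl pivalate | CC(C)(C)C(=O)OC[C@@](C)(CC(OC)OC)O[Si](C)(C)C(C)(C)C | intermediate
7 | (R)-2-(TBSO)-4,4-dimethoxy-2-methylbutan-1-ol | OC[C@@](C)(CC(OC)OC)O[Si](C)(C)C(C)(C)C | intermediate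
8 | (R)-2-(TBSO)-4,4-dimethoxy-2-methylbutanal | O=C[C@@](C)(CC(OC)OC)O[Si](C)(C)C(C)(C)C | intermediate
9 | 4-(TBSO)-6,6-dimethoxy-4-methylhex-1-yn-3-ol (C4 R; C3 mixture) | C#CC(O)[C@@](C)(CC(OC)OC)O[Si](C)(C)C(C)(C)C | intermediate
10 | acrolein | C=CC=O | starting material
11 | (±)-hex-1-en-4-yn-3-ol | C=CC(O)C#CC | intermediate
12 | (±)-(4Z)-5-iodohexa-1,4-dien-3-ol | OC(C=C)/C=C(/C)I | intermediate
13 | (3S,4Z)-5-iodohexa-1,4-dien-3-ol | O[C@@H](C=C)/C=C(/C)I | intermediate
14 | TBS ether of 13 | CC(C)(C)[Si](C)(C)O[C@@H](C=C)/C=C(/C)I | intermediate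
15 | ethyl 2-(hydroxymethyl)acrylate | C=C(CO)C(=O)OCC | starting material
16 | ethyl 2-[(TBSO)methyl]acrylate | C=C(CO[Si](C)(C)C(C)(C)C)C(=O)OCC | intermediate
17 | 2-[(TBSO)methyl]acrylic acid | C=C(CO[Si](C)(C)C(C)(C)C)C(=O)O | intermediate
18 | Z-enyne bis-TBS ether | C=C[C@H](O[Si](C)(C)C(C)(C)C)/C=C(/C)C#CC(O)[C@@](C)(CC(OC)OC)O[Si](C)(C)C(C)(C)C | intermediate
19 | ynone | C=C[C@H](O[Si](C)(C)C(C)(C)C)/C=C(/C)C#CC(=O)[C@@](C)(CC(OC)OC)O[Si](C)(C)C(C)(C)C | intermediate
20 | furanone alcohol | C=C[C@H](O)/C=C(/C)C1=CC(=O)[C@@](C)(CC(OC)OC)O1 | intermediate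
21 | acrylate ester of 20 | C=C[C@H](OC(=O)C(=C)CO[Si](C)(C)C(C)(C)C)/C=C(/C)C1=CC(=O)[C@@](C)(CC(OC)OC)O1 | intermediate
22 | butenolide (CH2OTBS) | O=C1O[C@H](/C=C(/C)C2=CC(=O)[C@@](C)(CC(OC)OC)O2)C=C1CO[Si](C)(C)C(C)(C)C | intermediate
23 | hydroxymethyl butenolide | O=C1O[C@H](/C=C(/C)C2=CC(=O)[C@@](C)(CC(OC)OC)O2)C=C1CO | intermediate
24 | bromomethyl butenolide | O=C1O[C@H](/C=C(/C)C2=CC(=O)[C@@](C)(CC(OC)OC)O2)C=C1CBr | intermediate
25 | aldehyde | O=C1O[C@H](/C=C(/C)C2=CC(=O)[C@@](C)(CC=O)O2)C=C1CBr | intermediate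
26 | C6-hydroxy macrocycle (deacyl-lychnopholide) | C=C1C(=O)O[C@@H]2/C=C(/C)C3=CC(=O)[C@@](C)(C[C@H](O)[C@@H]12)O3 | intermediate
27 | angelic acid ((Z)-2-methylbut-2-enoic acid) | C/C=C(/C)C(=O)O | starting material
28 | lychnopholide | C=C1C(=O)O[C@@H]2/C=C(/C)C3=CC(=O)[C@@](C)(C[C@H](OC(=O)/C(C)=C\C)[C@@H]12)O3 | target

**Total step count:** 24 steps. **Longest linear sequence:** 18 steps (1→2→3→4→5→6→7→8→15→16→17→18→19→20→21→22→23→24).

## Three steps most likely to fail
1. **Step 23 (macro-NHK).** Yield, or trans/anti selectivity in the strained 10-membered ring, may be poor. *Fallback:* do the C6–C7 bond-forming Barbier intermolecularly, using a 5-vinyl-3-(bromomethyl)butenolide and the C6 aldehyde on an acyclic furanone precursor bearing a C10 isopropenyl group, then close the ring at C9=C10 by RCM (Hoveyda–Grubbs II).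
2. **Step 19 (RCM).** The α-substituted acrylate may ring-close poorly, and the γ-acidic C8–H may racemise. *Fallback:* build the butenolide earlier, on the simple Z-vinyl iodide stage (acylate with 17, then RCM), then carry out Sonogashira and oxidation, and cyclise the hydroxy-ynone with neutral Au(I) catalysis after HF·pyridine desilylation instead of fluoride.
3. **Step 11 (lipase resolution).** Enantioselectivity may be insufficient. *Fallback:* oxidise racemic 12 (MnO2) to the dienone, reduce it with (S)-selective Ru-TsDPEN transfer hydrogenation (HCO2H/Et3N) to give 13, and recycle the wrong enantiomer by the same oxidation/reduction loop.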